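In a one-step world, left-handed substrate vanishes with a single rate constant k, so the fraction gone by time t is 1 − e^(−kt). Left-handed substrate is half of the pair charged, so I took left-handed product, in percent of the pair, as that half times this fraction.

| setting | grey | teal | Wednesday's | Monday's |
|---|---|---|---|---|
| left-handed substrate | 0.93 M | 0.62 M | 0.62 M | 0.62 M |
| right-handed substrate | 0.93 M | 0.62 M | 0.62 M | 0.62 M |
| coupling partner | 1.5 equiv | 0.75 equiv | 1.50 equiv | 1.50 equiv |
| free catalyst | 5 mol% | 5 mol% | 10 mol% | 5 mol% |
| added ligand | 120 mM | 120 mM | 200 mM | 120 mM |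
| temperature | 110 °C | 110 °C | 110 °C | 110 °C |
| remark | run made earlier | run made earlier |  |  |
| time |  |  | 20 min | 20 min |

| grey: time / min | grey: left-handed product / % | teal: time / min | teal: left-handed product / % |
|---|---|---|---|
| 0.500 | 0.8 | 1.00 | 1.1 |
| 0.833 | 2.7 | 2.00 | 1.6 |
| 1.33 | 3.9 | 3.00 | 2.8 |
| 2.00 | 7.0 | 4.00 | 4.8 |
| 3.00 | 9.4 | 5.00 | 4.7 |
| 5.00 | 13.5 | 6.00 | 6.0 |
| 8.00 | 21.1 | 8.00 | 7.7 |

(readings scatter by 0.5 percentage points)

- free catalyst is single-handed; left-handed substrate and right-handed substrate are mirror images of each other, charged as a racemate, each of them at the stated concentration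
- no earlier run changes the charge of added ligand; that part of a forecast is a guess

- which of the two ends with the higher amount of left-handed product, in percent of the left-handed substrate and right-handed substrate together charged ("neither" if they lie within 2 percentage points) (Wednesday's / Monday's / neither)
- left-handed product at the end, in percent of the left-handed substrate and right-handed substrate together charged, Wednesday's
- left-handed product at the end, in percent of the left-handed substrate and right-handed substrate together charged, Monday's

The grey and teal readings do not rise alike, so I asked what k goes with. I supposed that each catalyst molecule turns over in proportion to the partner it meets. The catalyst is charged as a loading m on left-handed substrate, so the fraction of left-handed substrate consumed per minute should go as m times B, the molarity of coupling partner. I froze B at its charge, which makes k a pseudo-first-order constant, and wrote κ = k/(mB).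

The grey run's reading at 8.00 min gives k = 0.0685 min⁻¹, and with B = 1.40 M that makes κ = 0.0164 M⁻¹ s⁻¹. The teal run's reading at 8.00 min gives k = 0.0209 min⁻¹, and with B = 0.465 M that makes κ = 0.0150 M⁻¹ s⁻¹, from a reading of 7.7% that carries a scatter of 0.5 percentage points. I kept their mean, 0.0157 M⁻¹ s⁻¹, as the turnover constant κ, the k of a flask per unit of loading and per molar of partner.

For Monday's, this gives k = 0.0437 min⁻¹ and, at 20 min, 29.2% of left-handed product. For Wednesday's, a loading of 10 mol% gives k = 0.0875 min⁻¹ and 41.3%, with added ligand not counted, since no earlier run changes it. The forecast also chose Wednesday's, with 37% for Wednesday's and 30% for Monday's. Its figure for Wednesday's lies below mine, and of the ligand it said: “The ligand effect is a guess”.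

The simulation gave 39.2% for Wednesday's and 28.3% for Monday's, so Wednesday's ended higher.

    free catalyst + left-handed substrate ⇌ catalyst intermediate A (K = 16.0 M⁻¹, k = 7.00 M⁻¹ s⁻¹, Ea = 68.0 kJ mol⁻¹, ΔH = 24.0 kJ mol⁻¹)
    free catalyst + right-handed substrate ⇌ catalyst intermediate B (K = 1.60 M⁻¹, k = 0.200 M⁻¹ s⁻¹, Ea = 55.0 kJ mol⁻¹, ΔH = −29.0 kJ mol⁻¹)
    coupling partner + catalyst intermediate A → free catalyst + left-handed product (k = 0.0190 M⁻¹ s⁻¹, Ea = 85.0 kJ mol⁻¹)
    coupling partner + catalyst intermediate B → free catalyst + right-handed product (k = 0.00910 M⁻¹ s⁻¹, Ea = 73.0 kJ mol⁻¹)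
    free catalyst + added ligand ⇌ idle complex, settled at all times (K = 7.40 M⁻¹, ΔH = −30.0 kJ mol⁻¹)
    (constants at 110 °C)

Wednesday's owes part of its left-handed product to catalyst intermediate B falling back to free catalyst and right-handed substrate: with that return taken away, Wednesday's gave 21.9% instead of 39.2%. Read back from Monday's end, κ stands at 0.0150 M⁻¹ s⁻¹, against 0.0157 M⁻¹ s⁻¹ from the early readings. The neighbouring flask is Monday's with 2 mol% of free catalyst; there 0.0157 M⁻¹ s⁻¹ gives k = 0.0175 min⁻¹ and 14.8%, and the flask gave 14.1%.

The readings come from a simulation from invented constants.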